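The reagent stands to the starting material at 0.700 in this flask, so, counted one for one, the reagent is charged short of the starting material.

| flask | starting material | reagent | protic impurity | capture agent | remark | time |
|---|---|---|---|---|---|---|
| ash | 0.25 M | 0.175 M | 0.025 M | 0.025 M | the very flask that is asked about, followed so far |  |
| flask | 0.25 M | 0.175 M | 0.0250 M | 0.0250 M |  | 10 min |

ash run (percent of the starting material charged)

| time / min | open intermediate / % | product / % |
|---|---|---|
| 0.167 | 24.4 | 3.4 |
| 0.333 | 29.1 | 11.7 |
| 1.33 | 22.4 | 35.8 |
| 5.00 | 21.0 | 36.9 |

(scatter of a reading: 0.5 percentage points)

* time up to 10 min at which open intermediate stands highest
* the amount of open intermediate, in percent of the starting material charged, at that time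
* earliest time at which at least nineteen twentieths of that best amount are there, in min
* latest time at which they still are, in min

Take the main steps first, assuming that one reagent opens one starting material and that open intermediate goes on to product. Open intermediate and product together can then reach 70.0% of the starting material charged, with the reagent as limiting reagent. Next add the protic impurity, taken to consume starting material one for one. It removes up to 10.0%, which leaves 90.0%, more than the reagent can open, so the number stays. Last add the capture agent, taken to remove open intermediate one for one. This gives the free level, what open intermediate and product together come to once reagent and capture agent are both used up, the reagent charge less the capture agent charge over the starting material charge: 60.0%. The ash run, this same flask followed so far, reads sums of 58.2% at 1.33 min and 57.9% at 5.00 min, just under the free level. The free level speaks of the sum, not of the peak of open intermediate, which has to be sought near the highest reading, 29.1% at 0.333 min.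

The forecast puts the peak at 0.37 min with 29.3%, and the window from 0.24 min to 0.62 min. It reaches the same limit for the sum by another road, “less 10% lost to the protic impurity”, where this reckoning charges the loss to the capture agent; the two charges are equal in this flask, so both give one number.

The flask peaks at 0.357 min with 29.1%, and the window runs from 0.234 min to 0.548 min, so the forecast holds within its margins.

    starting material + reagent ⇌ open intermediate (K = 180 L mol⁻¹, k = 0.280 L mol⁻¹ s⁻¹)
    open intermediate ⇌ product + by-product (K = 0.170 M, k = 0.0290 s⁻¹)
    starting material + protic impurity → quenched substrate (k = 0.390 L mol⁻¹ s⁻¹)
    open intermediate + capture agent → trapped intermediate (k = 0.130 L mol⁻¹ s⁻¹)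

At 10.0 min this flask holds 58.1% as open intermediate and product, against the free level of 60.0%, with trapped intermediate at 9.85%. A neighbour flask charged with 0.10 M of capture agent has a free level of 30.0%. At 10.0 min that neighbour holds 32.9% as open intermediate and product, above that level, with 9.64% of its capture agent still there, so the level's condition, capture agent used up, does not hold at that time. Its trapped intermediate stands at 36.1%, above its product at 24.4%, and its open intermediate peaks at 26.2%.

(The readings stem from a simulated flask for an exercise, noise included.)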